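**Clock first.** Time counts differently at each temperature, so I asked how many lifetimes of the intermediate each flask gets before it is read.

| setting | north-east | west | south-east | Friday's | Monday's | Tuesday's | Sunday's |
|---|---|---|---|---|---|---|---|
| substrate | 0.25 M | 0.25 M | 0.38 M | 0.25 M | 0.25 M | 0.25 M | 0.25 M |
| reagent | 0.15 M | 0.60 M | 0.30 M | 0.300 M | 0.300 M | 0.300 M | 0.300 M |
| temperature | −40 °C | −20 °C | −40 °C |  | −35 °C | −20 °C | −5 °C |
| remark | run made earlier | run made earlier | run made earlier | at −35 °C until 2.0 h, from then on at −5 °C |  |  |  |
| time |  |  |  | 2.5 h | 2.5 h | 2.5 h | 2.5 h |

north-east run (percent of the substrate charged)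

| time / h | target / % | substrate / % |
|---|---|---|
| 0.333 | 1.0 | 96.5 |
| 0.833 | 0 | 91.6 |
| 1.50 | 0 | 85.7 |
| 2.50 | 2.0 | 79.6 |

west run (percent of the substrate charged)

| time / min | target / % | substrate / % |
|---|---|---|
| 6.00 | 0.9 | 77.5 |
| 15.0 | 2.9 | 57.2 |
| 30.0 | 9.3 | 37.2 |
| 80.0 | 37.2 | 17.3 |

south-east run (percent of the substrate charged)

| time / h | target / % | substrate / % |
|---|---|---|
| 0.667 | 0.3 | 86.2 |
| 1.33 | 0.8 | 75.9 |
| 2.00 | 0 | 66.8 |
| 2.50 | 3.8 | 62.3 |

(each reading ± 1 percentage point)

- which flask leads in amount of target, in percent of the substrate charged ("all alike" within 1.5 percentage points) (Friday's / Monday's / Tuesday's / Sunday's / all alike)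
- how much target is there at the end, in percent of the substrate charged: Friday's
- how much target is there at the end, in percent of the substrate charged: Monday's
- how much target is there at the end, in percent of the substrate charged: Tuesday's
- how much target is there at the end, in percent of the substrate charged: Sunday's

- by-product is meant together with its idle adduct
- what may be going on: substrate + reagent -> intermediate + by-product; substrate + by-product <-> idle adduct; intermediate -> target

**The count.** I defined the lifetime count N as the first-order rate constant of intermediate → target multiplied by the time the flask spends there. While N is well below one and the first step runs roughly steadily, the intermediate rises roughly straight from zero, so its mean is half its end value, and target ≈ intermediate × N/2. Far above one, target follows what has passed the first step.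

**West estimate.** In the west run, target gained 28 percentage points between 30.0 min and 80.0 min. The gap, meaning what is neither substrate nor target, averaged 49.5%. So I read a rate constant at −20 °C of 0.676 /h, an estimate with the scatter of these readings.

**Cold doubt.** The last readings of the two −40 °C runs gave 0.0887 /h by the straight-rise rule. But the readings just before them were 0% and 0%, and the scatter is 1 point. Pooling those four readings, I took 0.0531 /h instead.

**Reading across.** Drawing ln k straight against temperature gave 0.100 /h at −35 °C and 4.56 /h at −5 °C. Monday's lifetime count is therefore 0.251, Tuesday's 1.69, Friday's 2.48 and Sunday's 11.4. One objection is that the gap also holds idle adduct, so these counts may run low. Another is that the extrapolation to −5 °C is long, but Sunday's count stays far above one. I expected Sunday's to lead, and Monday's target to be about 0.126 of its intermediate.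

**The forecast.** It named Sunday's, with Sunday's 87% (74% to 95%), Friday's 50% (40% to 60%), Tuesday's 43% (35% to 52%) and Monday's 6.5% (4% to 10%): “Target appears with a lag.”

**The result.** Sunday's led with 79.8%, against Friday's 50.5%, Tuesday's 43.9% and Monday's 3.63%, so the forecast stood 7.2 points high on Sunday's. At the end of Sunday's flask, substrate 7.99% and idle adduct 11.4% stood beside intermediate 0.798%. In Monday's flask, target over intermediate came to 0.132, against N/2 = 0.126.

    substrate + reagent → intermediate + by-product (k = 7.00 × 10⁻⁴ /M/s, Ea = 43.0 kJ/mol)
    substrate + by-product ⇌ idle adduct, settled at all times (K = 11.0 /M, ΔH = −11.0 kJ/mol)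
    intermediate → target (k = 2.70 × 10⁻⁴ /s, Ea = 81.0 kJ/mol)
    (constants at −20 °C)

**Second flask.** Monday's flask with 0.75 M of reagent keeps its time and temperature, so N stays 0.251. Its intermediate of 47.1% then gives 5.91% target, and the computed value is 6.90%.

Readings and results stem from a simulated flask from invented constants, noise included.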